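**Assumption:** the target SMILES contains no stereocentre and no stereogenic double bond, so the compound is achiral and needs no enantiocontrol. The cyclohexenone intermediates are racemic, and their stereocentres vanish on aromatisation.

## Retrosynthetic overview
1. Target 21 comes from benzyl ester 20 by hydrogenolysis; 20 is cut at the depside C(=O)–OAr bond into acid 18 and phenol 11.
2. 18 comes from methyl 2,4-dihydroxy-6-propylbenzoate 16 (di-O-methylation, saponification). 11 comes from methyl 2,4-dihydroxy-6-pentylbenzoate 6 (4-O-MOM, 2-O-Me, methyl to benzyl ester switch, MOM removal).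
3. Each resorcylate (6, 16) comes from a cyclohexane-1,3-dione ester (4, 14) by bromination–dehydrobromination.
4. Key C–C disconnection: intermolecular Michael addition of dimethyl malonate 2 to an (E)-enone (1 or 12), followed in the same pot by Dieckmann-type Claisen ring closure.
5. Ring order: the pentyl-bearing ring is built first (steps 1–2), the propyl-bearing ring second (steps 8–9); the two rings are joined last by esterification.

## Route

**Step 1**
Reactants: 1 (E)-non-3-en-2-one; 2 dimethyl malonate
Product: 4 methyl 2-hydroxy-4-oxo-6-pentylcyclohex-2-ene-1-carboxylate (racemic), via Michael adduct 3 (not isolated)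
Conditions: NaOMe (1.1 equiv), MeOH, 0 °C → reflux, 4 h; then cold aq. HCl
Reagents that add atoms: none
Why: The malonate anion adds 1,4 to the enone (intermolecular Michael addition, the key C–C bond) and the methyl-ketone enolate of 3 then closes the ring on a malonate ester (Dieckmann-type Claisen condensation), driven by the stabilised 1,3-dione enolate; the two racemic stereocentres are erased in step 2.

**Step 2**
Reactants: 4 methyl 2-hydroxy-4-oxo-6-pentylcyclohex-2-ene-1-carboxylate
Product: 6 methyl 2,4-dihydroxy-6-pentylbenzoate, via bromo dione 5 (not isolated)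
Conditions: Br2 (1.0 equiv), DMF, 0 °C, 1 h; then 80 °C, 12 h
Reagents that add atoms: none
Why: Bromination of the enolised 1,3-dione followed by thermal loss of HBr and tautomerisation (halogenation–dehydrohalogenation aromatisation) gives the resorcylate with the ester intact at 80 °C.

**Step 3**
Reactants: 6 methyl 2,4-dihydroxy-6-pentylbenzoate
Product: 7 methyl 2-hydroxy-4-(methoxymethoxy)-6-pentylbenzoate
Conditions: MOMCl (1.1 equiv), K2CO3, acetone, 0 °C → rt
Reagents that add atoms: chloromethyl methyl ether (MOMCl), COCCl
Why: The 2-OH is tied up in a hydrogen bond to the ester carbonyl, so Williamson etherification with one equivalent of MOMCl goes to the free, more acidic 4-OH.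

**Step 4**
Reactants: 7 methyl 2-hydroxy-4-(methoxymethoxy)-6-pentylbenzoate
Product: 8 methyl 2-methoxy-4-(methoxymethoxy)-6-pentylbenzoate
Conditions: MeI (3 equiv), K2CO3, DMF, 50 °C
Reagents that add atoms: iodomethane, CI
Why: With the 4-OH masked, the chelated 2-OH is O-methylated under more forcing Williamson ether conditions.

**Step 5**
Reactants: 8 methyl 2-methoxy-4-(methoxymethoxy)-6-pentylbenzoate
Product: 9 2-methoxy-4-(methoxymethoxy)-6-pentylbenzoic acid
Conditions: KOH (10 equiv), DMSO/H2O 4:1, 90 °C; then cold 1 M HCl to pH 4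
Reagents that add atoms: potassium hydroxide, [K+].[OH-]
Why: Poorly solvated hydroxide in wet DMSO saponifies the di-ortho-substituted ester (BAc2 ester hydrolysis), while the MOM acetal and aryl methyl ether are inert to base.

**Step 6**
Reactants: 9 2-methoxy-4-(methoxymethoxy)-6-pentylbenzoic acid
Product: 10 benzyl 2-methoxy-4-(methoxymethoxy)-6-pentylbenzoate
Conditions: BnBr (1.2 equiv), K2CO3, DMF, rt
Reagents that add atoms: benzyl bromide, BrCc1ccccc1
Why: SN2 O-alkylation of the carboxylate is insensitive to the ortho substituents that block acyl substitution, and it installs an ester removable later by hydrogenolysis.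

**Step 7**
Reactants: 10 benzyl 2-methoxy-4-(methoxymethoxy)-6-pentylbenzoate
Product: 11 benzyl 4-hydroxy-2-methoxy-6-pentylbenzoate
Conditions: conc. HCl (cat.), MeOH, 50 °C
Reagents that add atoms: none
Why: Acid-catalysed transacetalisation to methanol cleaves the MOM acetal, while the hindered benzyl ester does not transesterify under these mild conditions.

**Step 8**
Reactants: 12 (E)-hept-3-en-2-one; 2 dimethyl malonate
Product: 14 methyl 2-hydroxy-4-oxo-6-propylcyclohex-2-ene-1-carboxylate (racemic), via Michael adduct 13 (not isolated)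
Conditions: NaOMe (1.1 equiv), MeOH, 0 °C → reflux, 4 h; then cold aq. HCl
Reagents that add atoms: none
Why: Same intermolecular Michael addition followed by Dieckmann-type Claisen cyclisation as in step 1; the racemic stereocentres are erased in step 9.

**Step 9**
Reactants: 14 methyl 2-hydroxy-4-oxo-6-propylcyclohex-2-ene-1-carboxylate
Product: 16 methyl 2,4-dihydroxy-6-propylbenzoate, via bromo dione 15 (not isolated)
Conditions: Br2 (1.0 equiv), DMF, 0 °C, 1 h; then 80 °C, 12 h
Reagents that add atoms: none
Why: Halogenation–dehydrohalogenation aromatisation of the 1,3-dione, as in step 2.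

**Step 10**
Reactants: 16 methyl 2,4-dihydroxy-6-propylbenzoate
Product: 17 methyl 2,4-dimethoxy-6-propylbenzoate
Conditions: MeI (4 equiv), K2CO3, DMF, 50 °C
Reagents that add atoms: iodomethane, CI
Why: Exhaustive Williamson O-methylation of both phenols; excess MeI and warming also alkylate the chelated 2-OH.

**Step 11**
Reactants: 17 methyl 2,4-dimethoxy-6-propylbenzoate
Product: 18 2,4-dimethoxy-6-propylbenzoic acid
Conditions: KOH (10 equiv), DMSO/H2O 4:1, 100 °C; then 1 M HCl
Reagents that add atoms: potassium hydroxide, [K+].[OH-]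
Why: Saponification of the hindered ester with hydroxide in wet DMSO, with only base-stable aryl ethers present.

**Step 12**
Reactants: 18 2,4-dimethoxy-6-propylbenzoic acid; 11 benzyl 4-hydroxy-2-methoxy-6-pentylbenzoate
Product: 20 benzyl 4-[(2,4-dimethoxy-6-propylbenzoyl)oxy]-2-methoxy-6-pentylbenzoate, via mixed anhydride 19 (not isolated)
Conditions: TFAA (5 equiv), toluene, rt, 4 h; aq. NaHCO3 work-up
Reagents that add atoms: none
Why: TFAA turns the hindered, electron-rich acid into a trifluoroacetic mixed anhydride (in equilibrium with its acylium ion) that acylates the only free hydroxyl of 11 (mixed-anhydride esterification).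

**Step 13**
Reactants: 20 benzyl 4-[(2,4-dimethoxy-6-propylbenzoyl)oxy]-2-methoxy-6-pentylbenzoate
Product: 21 4-[(2,4-dimethoxy-6-propylbenzoyl)oxy]-2-methoxy-6-pentylbenzoic acid (target)
Conditions: H2 (1 atm), 10% Pd/C, EtOAc, rt
Reagents that add atoms: none
Why: Catalytic hydrogenolysis cleaves only the benzylic C–O bond, leaving the aryl ester, the methyl ethers and both arenes untouched.

## Compound list
1 | (E)-non-3-en-2-one | CCCCC/C=C/C(C)=O | starting material
2 | dimethyl malonate | COC(=O)CC(=O)OC | starting material
3 | dimethyl 2-(2-oxononan-4-yl)propanedioate (racemic, not isolated) | CCCCCC(CC(C)=O)C(C(=O)OC)C(=O)OC | intermediate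
4 | methyl 2-hydroxy-4-oxo-6-pentylcyclohex-2-ene-1-carboxylate (racemic, enol form of the 2,4-dione) | CCCCCC1CC(=O)C=C(O)C1C(=O)OC | intermediate
5 | methyl 3-bromo-2-hydroxy-4-oxo-6-pentylcyclohex-2-ene-1-carboxylate (racemic, not isolated; drawn as the kinetic 3-bromo isomer) | CCCCCC1CC(=O)C(Br)=C(O)C1C(=O)OC | intermediate
6 | methyl 2,4-dihydroxy-6-pentylbenzoate | CCCCCc1cc(O)cc(O)c1C(=O)OC | intermediate
7 | methyl 2-hydroxy-4-(methoxymethoxy)-6-pentylbenzoate | CCCCCc1cc(OCOC)cc(O)c1C(=O)OC | intermediate
8 | methyl 2-methoxy-4-(methoxymethoxy)-6-pentylbenzoate | CCCCCc1cc(OCOC)cc(OC)c1C(=O)OC | intermediate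
9 | 2-methoxy-4-(methoxymethoxy)-6-pentylbenzoic acid | CCCCCc1cc(OCOC)cc(OC)c1C(=O)O | intermediate
10 | benzyl 2-methoxy-4-(methoxymethoxy)-6-pentylbenzoate | CCCCCc1cc(OCOC)cc(OC)c1C(=O)OCc1ccccc1 | intermediate
11 | benzyl 4-hydroxy-2-methoxy-6-pentylbenzoate | CCCCCc1cc(O)cc(OC)c1C(=O)OCc1ccccc1 | intermediate
12 | (E)-hept-3-en-2-one | CCC/C=C/C(C)=O | starting material
13 | dimethyl 2-(2-oxoheptan-4-yl)propanedioate (racemic, not isolated) | CCCC(CC(C)=O)C(C(=O)OC)C(=O)OC | intermediate
14 | methyl 2-hydroxy-4-oxo-6-propylcyclohex-2-ene-1-carboxylate (racemic, enol form of the 2,4-dione) | CCCC1CC(=O)C=C(O)C1C(=O)OC | intermediate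
15 | methyl 3-bromo-2-hydroxy-4-oxo-6-propylcyclohex-2-ene-1-carboxylate (racemic, not isolated; drawn as the kinetic 3-bromo isomer) | CCCC1CC(=O)C(Br)=C(O)C1C(=O)OC | intermediate
16 | methyl 2,4-dihydroxy-6-propylbenzoate | CCCc1cc(O)cc(O)c1C(=O)OC | intermediate
17 | methyl 2,4-dimethoxy-6-propylbenzoate | CCCc1cc(OC)cc(OC)c1C(=O)OC | intermediate
18 | 2,4-dimethoxy-6-propylbenzoic acid | CCCc1cc(OC)cc(OC)c1C(=O)O | intermediate
19 | 2,4-dimethoxy-6-propylbenzoic trifluoroacetic anhydride (not isolated) | CCCc1cc(OC)cc(OC)c1C(=O)OC(=O)C(F)(F)F | intermediate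
20 | benzyl 4-[(2,4-dimethoxy-6-propylbenzoyl)oxy]-2-methoxy-6-pentylbenzoate | CCCCCc1cc(OC(=O)c2c(CCC)cc(OC)cc2OC)cc(OC)c1C(=O)OCc1ccccc1 | intermediate
21 | 4-[(2,4-dimethoxy-6-propylbenzoyl)oxy]-2-methoxy-6-pentylbenzoic acid | CCCCCc1cc(OC(=O)c2c(CCC)cc(OC)cc2OC)cc(OC)c1C(=O)O | target

## Summary
Total step count: 13.
Longest linear sequence: 9 steps (steps 1–7, then 12 and 13); the acid branch (steps 8–11) is 4 steps before the convergence.

**Three steps most likely to fail**

Step 2 (aromatisation; risks are ring over-bromination or ester loss on heating). Fallback: setting out from 4, brominate deliberately to completion with 3 equiv Br2 in acetic acid at rt, which gives the stable aromatic methyl 3,5-dibromo-2,4-dihydroxy-6-pentylbenzoate F1. Both ring bromines are then removed by hydrogenolysis (H2, Pd/C, NaOAc, MeOH, rt), which brings the route back at 6. This replaces a delicate one-equivalent halogenation–elimination by an exhaustive bromination and reductive dehalogenation.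

Step 5 (saponification of the di-ortho-substituted ester; risks are incomplete hydrolysis or MOM loss on acidification). Fallback: setting out from 8, avoid acyl substitution altogether by a redox detour. LiAlH4 in THF (0 °C → rt) reduces the ester to [2-methoxy-4-(methoxymethoxy)-6-pentylphenyl]methanol F2. MnO2 in CH2Cl2 oxidises the benzylic alcohol to 2-methoxy-4-(methoxymethoxy)-6-pentylbenzaldehyde F3. Pinnick oxidation (NaClO2, NaH2PO4, 2-methyl-2-butene, t-BuOH/H2O) then gives the acid, and the route is rejoined at 9.

Step 12 (depside coupling of a 2,6-disubstituted acid; risks are slow acylation or trifluoroacetylation of the phenol). Fallback: setting out from 18, make and isolate the acyl chloride with oxalyl chloride and catalytic DMF in CH2Cl2, giving 2,4-dimethoxy-6-propylbenzoyl chloride F4. This is then added to phenol 11 with Et3N and catalytic DMAP in CH2Cl2 (0 °C → rt), so the acyl transfer runs through an acylpyridinium species instead of a mixed anhydride, and the route is rejoined at 20.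

## Further compounds
F1 | step 2 | methyl 3,5-dibromo-2,4-dihydroxy-6-pentylbenzoate | CCCCCc1c(Br)c(O)c(Br)c(O)c1C(=O)OC
F2 | step 5 | [2-methoxy-4-(methoxymethoxy)-6-pentylphenyl]methanol | CCCCCc1cc(OCOC)cc(OC)c1CO
F3 | step 5 | 2-methoxy-4-(methoxymethoxy)-6-pentylbenzaldehyde | CCCCCc1cc(OCOC)cc(OC)c1C=O
F4 | step 12 | 2,4-dimethoxy-6-propylbenzoyl chloride | CCCc1cc(OC)cc(OC)c1C(Cl)=O
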